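**Strategy.** Everything rests on closing the ten-membered carbocycle last, between C1 and C2. C1 is the β-carbon of the C1=C10–C14 enoate and C2 the carbon beside the C3 carbinol: both are natural acceptor sites, so they are joined as two electrophiles in a nickel-catalysed reductive coupling of an (E)-β-iodoacrylate with the primary iodide of an iodohydrin. In one operation this forms the C1–C2 bond and the ring with the C1=C10 geometry and the free C3 hydroxyl intact. The precursor is the complete, protecting-group-free seco-lactone: the trans-fused α-methylene-γ-butyrolactone (C6, C7), the cis C4=C5 olefin and the C8 epoxyangelate are already in place.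

Key step: step 16

Remark: locants C1–C15 in the text are those of the germacranolide skeleton of the target (C12 lactone carbonyl, C13 exo-methylene, C14 ester carbon, C15 methyl), and in steps 3 and 14 the ligand antipode meant is the one that addresses the stated aldehyde face.

**Route**

Step 1
Reactants: 1 but-2-yn-1-ol
Product: 3 (Z)-3-iodobut-2-en-1-ol, via sodium alkenylalanate 2 (not isolated)
Conditions: NaAlH2(OCH2CH2OMe)2, THF, 0 °C to rt; then I2, −78 °C
Reagents that add atoms: iodine, II
Why: Alkoxide-directed trans-hydroalumination puts aluminium on the methyl-bearing carbon inside a five-membered alanate, and iodinolysis with retention should give the (Z)-iodoalkene that carries the later C4=C5 geometry (hydroalumination–iodination of a propargylic alcohol).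

Step 2
Reactants: 3 (Z)-3-iodobut-2-en-1-ol
Product: 4 (Z)-3-iodobut-2-enal
Conditions: MnO2, CH2Cl2, rt
Reagents that add atoms: none
Why: Activated MnO2 oxidizes the allylic alcohol under neutral conditions that should leave the vinyl iodide and the Z geometry untouched (allylic oxidation).

Step 3
Reactants: 4 (Z)-3-iodobut-2-enal; 5 methyl propiolate
Product: 6 methyl (4R,5Z)-4-hydroxy-6-iodohept-5-en-2-ynoate
Conditions: Me2Zn, (S,S)-ProPhenol (20 mol %), Ph3PO, toluene, 4 °C
Reagents that add atoms: none
Why: The dinuclear zinc–ProPhenol catalyst should deliver the zinc alkynylide of 5 to the Si face of the enal (Trost asymmetric alkynylation), which sets the carbinol centre, C6 of the target, as 4R.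

Step 4
Reactants: 6 methyl (4R,5Z)-4-hydroxy-6-iodohept-5-en-2-ynoate
Product: 8 (5S)-5-[(1Z)-2-iodoprop-1-en-1-yl]furan-2(5H)-one, via hydroxy dienoate 7 (not isolated)
Conditions: [(Ph3P)CuH]6, H2O, toluene, rt; then PPTS (cat.), CH2Cl2
Reagents that add atoms: none
Why: syn-Hydrocupration and protonolysis of the ynoate (Stryker reduction) should give the (Z)-γ-hydroxy enoate, which lactonizes without touching the vinyl iodide or the carbinol centre (its descriptor changes to S only through the CIP priorities).

Step 5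
Reactants: 8 (5S)-5-[(1Z)-2-iodoprop-1-en-1-yl]furan-2(5H)-one
Product: 9 (5S)-3-(hydroxymethyl)-5-[(1Z)-2-iodoprop-1-en-1-yl]furan-2(5H)-one
Conditions: aq. HCHO, imidazole, THF/H2O, rt
Reagents that add atoms: formaldehyde, C=O
Why: Morita–Baylis–Hillman hydroxymethylation of the butenolide installs C13 on the α-carbon (C11) under conditions mild enough that the γ-stereocenter should survive.

Step 6
Reactants: 9 (5S)-3-(hydroxymethyl)-5-[(1Z)-2-iodoprop-1-en-1-yl]furan-2(5H)-one
Product: 10 (5S)-3-(bromomethyl)-5-[(1Z)-2-iodoprop-1-en-1-yl]furan-2(5H)-one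
Conditions: PBr3, Et2O, 0 °C
Reagents that add atoms: phosphorus tribromide, BrP(Br)Br
Why: PBr3 converts the primary allylic alcohol into the allylic bromide, the precursor of a ring-embedded 2-(alkoxycarbonyl)allyl nucleophile.

Step 7
Reactants: 5 methyl propiolate
Product: 12 methyl (2E)-2-[(tributylstannyl)methylidene]pent-4-enoate, via vinylcopper adduct 11 (not isolated)
Conditions: Bu3SnH, LiN(iPr)2, THF, −78 °C; CuBr·SMe2; then 5, −78 °C; then allyl bromide, HMPA, −78 to −30 °C
Reagents that add atoms: tributyltin hydride, CCCC[SnH](CCCC)CCCC; allyl bromide, C=CCBr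
Why: syn-Stannylcupration of the ynoate puts tin on the terminal carbon (future C1) and copper on the ester-bearing carbon (future C10), and alkylation of the vinylcopper with retention at low temperature should place the allyl group cis to tin, that is tin trans to the ester.

Step 8
Reactants: 12 methyl (2E)-2-[(tributylstannyl)methylidene]pent-4-enoate
Product: 13 methyl (2E)-2-(2-oxoethyl)-3-(tributylstannyl)prop-2-enoate
Conditions: OsO4 (cat.), NaIO4, 2,6-lutidine, dioxane/H2O, rt
Reagents that add atoms: sodium periodate, [Na+].[O-]I(=O)(=O)=O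
Why: Lemieux–Johnson cleavage should select the electron-rich terminal vinyl group over the hindered, electron-poor stannylacrylate and gives the aldehyde whose carbonyl carbon becomes C8.

Step 9
Reactants: 14 angelic acid
Product: 15 (2Z)-2-methylbut-2-en-1-ol
Conditions: LiAlH4, Et2O, 0 °C
Reagents that add atoms: none
Why: Hydride reduction of the unsaturated acid gives the allylic alcohol with the Z geometry retained.

Step 10
Reactants: 15 (2Z)-2-methylbut-2-en-1-ol
Product: 16 [(2S,3R)-2,3-dimethyloxiran-2-yl]methanol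
Conditions: Ti(OiPr)4 (10 mol %), L-(+)-diethyl tartrate, t-BuOOH, 4 Å MS, CH2Cl2, −20 °C
Reagents that add atoms: tert-butyl hydroperoxide, CC(C)(C)OO
Why: Sharpless asymmetric epoxidation with the L-(+)-tartrate should deliver oxygen to the face that gives the (2S,3R)-epoxy alcohol, the cis relation of CH2OH and the C3 methyl coming from the Z olefin.

Step 11
Reactants: 16 [(2S,3R)-2,3-dimethyloxiran-2-yl]methanol
Product: 17 (2R,3R)-2,3-dimethyloxirane-2-carboxylic acid
Conditions: RuCl3 (cat.), NaIO4, MeCN/EtOAc/H2O, 0 °C to rt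
Reagents that add atoms: water, O
Why: Catalytic RuO4 oxidation takes the primary alcohol to the acid without opening the epoxide (the C2 descriptor changes to R only through the CIP priorities).

Step 12
Reactants: 10 (5S)-3-(bromomethyl)-5-[(1Z)-2-iodoprop-1-en-1-yl]furan-2(5H)-one; 13 methyl (2E)-2-(2-oxoethyl)-3-(tributylstannyl)prop-2-enoate
Product: 18 methyl (2E)-2-{(2S)-2-hydroxy-2-[(2S,3R)-2-[(1Z)-2-iodoprop-1-en-1-yl]-4-methylidene-5-oxooxolan-3-yl]ethyl}-3-(tributylstannyl)prop-2-enoate
Conditions: In powder, THF/H2O (1:1), rt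
Reagents that add atoms: none
Why: In this Barbier-type indium allylation the allylindium from 10 should attack 13 through ring carbon C7 on the face opposite the C6 substituent (trans lactone, C7 R) and, through a closed chair with the aldehyde chain equatorial, give the 8S carbinol that the inverting esterification needs.

Step 13
Reactants: 18 (the 8S alcohol of step 12); 17 (2R,3R)-2,3-dimethyloxirane-2-carboxylic acid
Product: 19 methyl (2E)-2-{(2R)-2-{[(2R,3R)-2,3-dimethyloxirane-2-carbonyl]oxy}-2-[(2S,3R)-2-[(1Z)-2-iodoprop-1-en-1-yl]-4-methylidene-5-oxooxolan-3-yl]ethyl}-3-(tributylstannyl)prop-2-enoate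
Conditions: PPh3, DIAD, toluene, 0 °C to rt
Reagents that add atoms: none
Why: Mitsunobu esterification proceeds with SN2 inversion at C8 and should turn the 8S alcohol into the 8R epoxyangelate, the betaine being preformed so that free phosphine does not add to the α-methylene lactone.

Step 14
Reactants: 19 (the 8R epoxyangelate of step 13)
Product: 20 methyl (2E)-2-{(2R)-2-[(2R,3R)-2-[(1Z,3R)-4-chloro-3-hydroxy-2-methylbut-1-en-1-yl]-4-methylidene-5-oxooxolan-3-yl]-2-{[(2R,3R)-2,3-dimethyloxirane-2-carbonyl]oxy}ethyl}-3-(tributylstannyl)prop-2-enoate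
Conditions: ClCH2CHO, CrCl2 (10 mol %), Kishi oxazoline–sulfonamide ligand, NiCl2·(2,9-dimethyl-1,10-phenanthroline) (2 mol %), Mn, Cp2ZrCl2, LiCl, MeCN, rt
Reagents that add atoms: chloroacetaldehyde, O=CCCl
Why: In this asymmetric Nozaki–Hiyama–Kishi coupling zerovalent nickel inserts into the C4–I bond, the alkenyl group passes to trivalent chromium with retention of the Z olefin, and ligand-controlled Re-face addition to the aldehyde should set C3 (3R in 20), the stannane and esters being spectators.

Step 15
Reactants: 20 (the chlorohydrin of step 14)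
Product: 22 methyl (2E)-2-{(2R)-2-{[(2R,3R)-2,3-dimethyloxirane-2-carbonyl]oxy}-2-[(2R,3R)-2-[(1Z,3R)-3-hydroxy-4-iodo-2-methylbut-1-en-1-yl]-4-methylidene-5-oxooxolan-3-yl]ethyl}-3-iodoprop-2-enoate, via iodohydrin stannane 21 (not isolated)
Conditions: NaI, acetone, 55 °C; then I2, CH2Cl2, 0 °C
Reagents that add atoms: sodium iodide, [Na+].[I-]; iodine, II
Why: Finkelstein exchange turns the primary chloride into the iodide, and iododestannylation with retention then gives the (E)-β-iodoacrylate, so both coupling handles appear only now.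

Step 16
Reactants: 22 (the diiodide of step 15)
Product: 23 CNP0143679.1, methyl (1(10)E,3S,4Z,6R,7R,8R)-8-{[(2R,3R)-2,3-dimethyloxirane-2-carbonyl]oxy}-3-hydroxy-12-oxogermacra-1(10),4,11(13)-trieno-12,6-lacton-14-oate
Conditions: NiBr2·dme (30 mol %), 4,4′-di-tert-butyl-2,2′-bipyridine, Mn powder, DMA, rt, syringe-pump addition to 2 mM
Reagents that add atoms: none
Why: Zerovalent nickel inserts into the C1–I bond of the β-iodoacrylate, monovalent nickel abstracts iodine from C2 to give the primary radical, the radical is captured at the alkenylnickel centre and reductive elimination from trivalent nickel forms C1–C2, manganese returning the catalyst to the low-valent state. The closest known reaction is the nickel-catalysed reductive cross-electrophile coupling of vinyl halides with alkyl halides (Weix type), which tolerates free hydroxyl groups and esters. The ten-membered carbocycle closes in the endo sense, both C1 and C10 becoming ring atoms, by C(sp2)–C(sp3) bond formation within an eleven-membered nickelacycle. No stereocenter is created, and the olefin geometry comes from the (E)-iodoacrylate with retention, which places C2 cis to C9. The step needs cross-selectivity between the two C–I bonds, ring closure instead of oligomerization, and no trapping of the C2 radical by the C11=C13 acceptor. The different activation modes of the sp2 and sp3 iodides should give the first, while the trans-fused lactone, the cis C4=C5 olefin and high dilution hold C2 near C1 and favour the others.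

**Compound list**

1 | but-2-yn-1-ol | CC#CCO | starting material
2 | sodium alkenylalanate (five-membered oxa-alumina ring from 1) | [Na+].CC1=CCO[Al-]1(OCCOC)OCCOC | intermediate
3 | (Z)-3-iodobut-2-en-1-ol | C/C(I)=C/CO | intermediate
4 | (Z)-3-iodobut-2-enal | C/C(I)=C/C=O | intermediate
5 | methyl propiolate | C#CC(=O)OC | starting material
6 | methyl (4R,5Z)-4-hydroxy-6-iodohept-5-en-2-ynoate | COC(=O)C#C[C@H](O)/C=C(/C)I | intermediate
7 | methyl (2Z,4S,5Z)-4-hydroxy-6-iodohepta-2,5-dienoate | COC(=O)/C=C\[C@H](O)/C=C(/C)I | intermediate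
8 | (5S)-5-[(1Z)-2-iodoprop-1-en-1-yl]furan-2(5H)-one | O=C1C=C[C@@H](/C=C(/C)I)O1 | intermediate
9 | (5S)-3-(hydroxymethyl)-5-[(1Z)-2-iodoprop-1-en-1-yl]furan-2(5H)-one | O=C1C(CO)=C[C@@H](/C=C(/C)I)O1 | intermediate
10 | (5S)-3-(bromomethyl)-5-[(1Z)-2-iodoprop-1-en-1-yl]furan-2(5H)-one | O=C1C(CBr)=C[C@@H](/C=C(/C)I)O1 | intermediate
11 | methyl (2Z)-2-cuprio-3-(tributylstannyl)prop-2-enoate | COC(=O)/C([Cu])=C/[Sn](CCCC)(CCCC)CCCC | intermediate
12 | methyl (2E)-2-[(tributylstannyl)methylidene]pent-4-enoate | C=CC/C(=C\[Sn](CCCC)(CCCC)CCCC)C(=O)OC | intermediate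
13 | methyl (2E)-2-(2-oxoethyl)-3-(tributylstannyl)prop-2-enoate | O=CC/C(=C\[Sn](CCCC)(CCCC)CCCC)C(=O)OC | intermediate
14 | angelic acid, (2Z)-2-methylbut-2-enoic acid | C/C=C(/C)C(=O)O | starting material
15 | (2Z)-2-methylbut-2-en-1-ol | C/C=C(/C)CO | intermediate
16 | [(2S,3R)-2,3-dimethyloxiran-2-yl]methanol | OC[C@]1(C)O[C@@H]1C | intermediate
17 | (2R,3R)-2,3-dimethyloxirane-2-carboxylic acid | OC(=O)[C@]1(C)O[C@@H]1C | intermediate
18 | methyl (2E)-2-{(2S)-2-hydroxy-2-[(2S,3R)-2-[(1Z)-2-iodoprop-1-en-1-yl]-4-methylidene-5-oxooxolan-3-yl]ethyl}-3-(tributylstannyl)prop-2-enoate | C=C1C(=O)O[C@H](/C=C(/C)I)[C@H]1[C@@H](O)C/C(=C\[Sn](CCCC)(CCCC)CCCC)C(=O)OC | intermediate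
19 | methyl (2E)-2-{(2R)-2-{[(2R,3R)-2,3-dimethyloxirane-2-carbonyl]oxy}-2-[(2S,3R)-2-[(1Z)-2-iodoprop-1-en-1-yl]-4-methylidene-5-oxooxolan-3-yl]ethyl}-3-(tributylstannyl)prop-2-enoate | C=C1C(=O)O[C@H](/C=C(/C)I)[C@H]1[C@@H](C/C(=C\[Sn](CCCC)(CCCC)CCCC)C(=O)OC)OC(=O)[C@]2(C)O[C@@H]2C | intermediate
20 | methyl (2E)-2-{(2R)-2-[(2R,3R)-2-[(1Z,3R)-4-chloro-3-hydroxy-2-methylbut-1-en-1-yl]-4-methylidene-5-oxooxolan-3-yl]-2-{[(2R,3R)-2,3-dimethyloxirane-2-carbonyl]oxy}ethyl}-3-(tributylstannyl)prop-2-enoate | C=C1C(=O)O[C@H](/C=C(/C)[C@@H](O)CCl)[C@H]1[C@@H](C/C(=C\[Sn](CCCC)(CCCC)CCCC)C(=O)OC)OC(=O)[C@]2(C)O[C@@H]2C | intermediate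
21 | methyl (2E)-2-{(2R)-2-{[(2R,3R)-2,3-dimethyloxirane-2-carbonyl]oxy}-2-[(2R,3R)-2-[(1Z,3R)-3-hydroxy-4-iodo-2-methylbut-1-en-1-yl]-4-methylidene-5-oxooxolan-3-yl]ethyl}-3-(tributylstannyl)prop-2-enoate | C=C1C(=O)O[C@H](/C=C(/C)[C@@H](O)CI)[C@H]1[C@@H](C/C(=C\[Sn](CCCC)(CCCC)CCCC)C(=O)OC)OC(=O)[C@]2(C)O[C@@H]2C | intermediate
22 | methyl (2E)-2-{(2R)-2-{[(2R,3R)-2,3-dimethyloxirane-2-carbonyl]oxy}-2-[(2R,3R)-2-[(1Z,3R)-3-hydroxy-4-iodo-2-methylbut-1-en-1-yl]-4-methylidene-5-oxooxolan-3-yl]ethyl}-3-iodoprop-2-enoate | C=C1C(=O)O[C@H](/C=C(/C)[C@@H](O)CI)[C@H]1[C@@H](C/C(=C\I)C(=O)OC)OC(=O)[C@]2(C)O[C@@H]2C | intermediate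
23 | CNP0143679.1, methyl (1(10)E,3S,4Z,6R,7R,8R)-8-{[(2R,3R)-2,3-dimethyloxirane-2-carbonyl]oxy}-3-hydroxy-12-oxogermacra-1(10),4,11(13)-trieno-12,6-lacton-14-oate | C=C1C(=O)O[C@@H]2/C=C(/C)[C@@H](O)C/C=C(/C(=O)OC)C[C@@H](OC(=O)[C@]3(C)O[C@@H]3C)[C@@H]12 | target

**Step count and risks**

Total step count: 16. Longest linear sequence: 11 steps (steps 1–6 and 12–16).

Steps most likely to fail:

Step 16 (ring closure). Oligomerization by intermolecular coupling, premature reduction of the primary iodide, or addition of the C2 radical to the exo-methylene lactone may outrun ring closure. The fallback replaces nickel catalysis by a tin-radical chain vinylation. It sets out from 20: Finkelstein exchange (NaI, acetone, 55 °C) gives the iodohydrin stannane 21, this time isolated. Slow addition of 21 and AIBN (cat.) to benzene at 80 °C (1 mM) generates the C2 radical, which adds to C1 of the β-stannylacrylate. β-Scission then expels the tributyltin radical, which carries the chain by iodine abstraction, and the route is rejoined at 23.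

Step 13 (inverting esterification). Displacement at the hindered C8 may be slow and lose to elimination toward C7, or inversion may be incomplete; the same remedy applies if step 12 delivers a mixture at C8. The fallback is a redox relay followed by acylation with retention. It sets out from 18: Dess–Martin periodinane (NaHCO3, CH2Cl2) should give the C8 ketone F1. (S)-Me-CBS oxazaborolidine with BH3·SMe2 (−30 °C) should reduce it under reagent control to the (8R)-alcohol F2. Esterification of F2 with 17 (DCC, DMAP, CH2Cl2) proceeds with retention and rejoins the route at 19.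

Step 14 (C3–C4 coupling). Facial selectivity at the small aldehyde may be poor, or the α-chloroaldehyde may be reduced by low-valent chromium. The fallback is a non-selective coupling followed by a reagent-controlled reduction. It sets out from 19: coupling with chloroacetaldehyde under achiral conditions (CrCl2, NiCl2 (cat.), DMSO/THF) gives the C3-epimeric chlorohydrins F3. MnO2 oxidizes the allylic alcohol to the (Z)-chloromethyl enone F4. (R)-Me-CBS oxazaborolidine with catecholborane (−78 °C) should return the single (3R)-chlorohydrin, and the route is rejoined at 20.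

Further compounds
F0 | step 16 | none | none
F1 | step 13 | methyl (2E)-2-{2-[(2S,3S)-2-[(1Z)-2-iodoprop-1-en-1-yl]-4-methylidene-5-oxooxolan-3-yl]-2-oxoethyl}-3-(tributylstannyl)prop-2-enoate | C=C1C(=O)O[C@H](/C=C(/C)I)[C@H]1C(=O)C/C(=C\[Sn](CCCC)(CCCC)CCCC)C(=O)OC
F2 | step 13 | methyl (2E)-2-{(2R)-2-hydroxy-2-[(2S,3R)-2-[(1Z)-2-iodoprop-1-en-1-yl]-4-methylidene-5-oxooxolan-3-yl]ethyl}-3-(tributylstannyl)prop-2-enoate | C=C1C(=O)O[C@H](/C=C(/C)I)[C@H]1[C@H](O)C/C(=C\[Sn](CCCC)(CCCC)CCCC)C(=O)OC
F3 | step 14 | C3-epimeric mixture of 20, methyl (2E)-2-{(2R)-2-[(2R,3R)-2-[(1Z)-4-chloro-3-hydroxy-2-methylbut-1-en-1-yl]-4-methylidene-5-oxooxolan-3-yl]-2-{[(2R,3R)-2,3-dimethyloxirane-2-carbonyl]oxy}ethyl}-3-(tributylstannyl)prop-2-enoate | C=C1C(=O)O[C@H](/C=C(/C)C(O)CCl)[C@H]1[C@@H](C/C(=C\[Sn](CCCC)(CCCC)CCCC)C(=O)OC)OC(=O)[C@]2(C)O[C@@H]2C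
F4 | step 14 | methyl (2E)-2-{(2R)-2-[(2R,3R)-2-[(1Z)-4-chloro-2-methyl-3-oxobut-1-en-1-yl]-4-methylidene-5-oxooxolan-3-yl]-2-{[(2R,3R)-2,3-dimethyloxirane-2-carbonyl]oxy}ethyl}-3-(tributylstannyl)prop-2-enoate | C=C1C(=O)O[C@H](/C=C(/C)C(=O)CCl)[C@H]1[C@@H](C/C(=C\[Sn](CCCC)(CCCC)CCCC)C(=O)OC)OC(=O)[C@]2(C)O[C@@H]2C
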